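**Strategy.** Everything rests on making the C2–C3 bond of the chromanone by C–H insertion: the carbene carbon of an α-aryl-α-diazo ketone (future C3, bearing ring B) inserts into the O–CH3 group ortho to the aroyl carbonyl on ring A, so that an ordinary methoxy carbon becomes C2. This one Rh(II)-catalysed step closes the pyranone ring and sets the base-labile C3 stereocentre under neutral conditions, using the fact that C2 is an O-bound CH2 next to a benzylic α-keto CH. The precursor is an achiral, fully silylated diazo deoxybenzoin built from two benzaldehydes; the 1,1-dimethylallyl group is installed beforehand by aromatic Claisen rearrangement.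

Key step: step 9

Remark on the chemistry: compounds 1 and 4 are taken as purchased. The stereocentre of the target is assigned 3S from the SMILES (C4 > C2 > C1' > H). In step 9, the enantiomer of Rh2(PTTL)4 that delivers 3S is meant.

**Step 1**
Reactants: 1 4-hydroxy-2-methoxybenzaldehyde; 2 triisopropylsilyl chloride
Product: 3 2-methoxy-4-(triisopropylsilyloxy)benzaldehyde
Conditions: TIPSCl, imidazole, DMF, rt
Reagents that add atoms: triisopropylsilyl chloride, CC(C)[Si](Cl)(C(C)C)C(C)C
Why: Imidazole-promoted silylation of the only phenol should give a robust aryl silyl ether that is later removed by fluoride without base.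

**Step 2**
Reactants: 4 2,3,4-trihydroxybenzaldehyde; 5 prenyl bromide (1-bromo-3-methylbut-2-ene)
Product: 6 2,3-dihydroxy-4-(3-methylbut-2-enyloxy)benzaldehyde
Conditions: prenyl bromide (1.05 equiv), NaHCO3, DMF, 40 °C
Reagents that add atoms: prenyl bromide, CC(C)=CCBr
Why: Williamson etherification should occur only at O4, because the 4-OH (para to CHO, not hydrogen-bonded to it) is the one phenol that bicarbonate ionises.

**Step 3**
Reactants: 6 2,3-dihydroxy-4-(3-methylbut-2-enyloxy)benzaldehyde
Product: 8 2,3,4-trihydroxy-5-(2-methylbut-3-en-2-yl)benzaldehyde, via ortho-dienone 7 (not isolated)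
Conditions: EtOH/H2O (4:1), sealed tube, 130 °C, argon
Reagents that add atoms: none
Why: The aromatic Claisen rearrangement ([3,3]) can deliver the inverted allyl unit only to C5, since the para position carries CHO and the other ortho position carries OH, and dienone 7 then tautomerises to the phenol.

**Step 4**
Reactants: 8 2,3,4-trihydroxy-5-(2-methylbut-3-en-2-yl)benzaldehyde; 9 iodomethane
Product: 10 2,3-dihydroxy-4-methoxy-5-(2-methylbut-3-en-2-yl)benzaldehyde
Conditions: MeI (1.1 equiv), NaHCO3, DMF, 40 °C
Reagents that add atoms: iodomethane, CI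
Why: Williamson methylation should again select the most acidic 4-OH (para to CHO), and the small electrophile should tolerate the neighbouring quaternary carbon.

**Step 5**
Reactants: 10 2,3-dihydroxy-4-methoxy-5-(2-methylbut-3-en-2-yl)benzaldehyde; 11 tert-butyldimethylsilyl triflate
Product: 12 2,3-bis(tert-butyldimethylsilyloxy)-4-methoxy-5-(2-methylbut-3-en-2-yl)benzaldehyde
Conditions: TBSOTf (2.4 equiv), 2,6-lutidine, CH2Cl2, 0 °C to rt
Reagents that add atoms: tert-butyldimethylsilyl triflate, CC(C)(C)[Si](C)(C)OS(=O)(=O)C(F)(F)F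
Why: Silyl triflate silylation should cap both the hydrogen-bonded 2-OH and the flanked 3-OH, giving ethers that carry no C–H on the atom next to oxygen (needed in step 9) and that cannot migrate because no free phenol is left.

**Step 6**
Reactants: 12 2,3-bis(tert-butyldimethylsilyloxy)-4-methoxy-5-(2-methylbut-3-en-2-yl)benzaldehyde; 13 p-toluenesulfonyl hydrazide
Product: 14 (E)-N'-[2,3-bis(tert-butyldimethylsilyloxy)-4-methoxy-5-(2-methylbut-3-en-2-yl)benzylidene]-4-methylbenzenesulfonohydrazide
Conditions: TsNHNH2, MeOH, rt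
Reagents that add atoms: p-toluenesulfonyl hydrazide, Cc1ccc(cc1)S(=O)(=O)NN
Why: Condensation of an aryl aldehyde with tosylhydrazide is a reliable hydrazone formation and needs no added acid or base.

**Step 7**
Reactants: 14 tosylhydrazone of the ring-B aldehyde; 3 2-methoxy-4-(triisopropylsilyloxy)benzaldehyde
Product: 16 1-[2-methoxy-4-(triisopropylsilyloxy)phenyl]-2-[2,3-bis(tert-butyldimethylsilyloxy)-4-methoxy-5-(2-methylbut-3-en-2-yl)phenyl]ethan-1-one, via aryldiazomethane 15 (not isolated)
Conditions: 14 (1.5 equiv), K2CO3, 1,4-dioxane, 110 °C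
Reagents that add atoms: none
Why: Bamford–Stevens generation of aryldiazomethane 15 from the hydrazone salt, addition to the aldehyde carbonyl of 3 and 1,2-hydride shift with loss of N2 (aldehyde homologation, formal formyl C–H insertion) should give the deoxybenzoin with the carbonyl on ring A.

**Step 8**
Reactants: 16 deoxybenzoin; 17 4-acetamidobenzenesulfonyl azide (p-ABSA)
Product: 18 2-diazo-1-[2-methoxy-4-(triisopropylsilyloxy)phenyl]-2-[2,3-bis(tert-butyldimethylsilyloxy)-4-methoxy-5-(2-methylbut-3-en-2-yl)phenyl]ethan-1-one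
Conditions: p-ABSA (1.3 equiv), DBU (1.5 equiv), dry MeCN, 0 °C to rt
Reagents that add atoms: 4-acetamidobenzenesulfonyl azide, CC(=O)Nc1ccc(cc1)S(=O)(=O)N=[N+]=[N-]
Why: Regitz diazo transfer should proceed directly on the methylene that is both benzylic and α to the aryl ketone, as it does for deoxybenzoins in general.

**Step 9**
Reactants: 18 α-aryl-α-diazo ketone
Product: 19 (3S)-3-[2,3-bis(tert-butyldimethylsilyloxy)-4-methoxy-5-(2-methylbut-3-en-2-yl)phenyl]-7-(triisopropylsilyloxy)chroman-4-one
Conditions: Rh2(PTTL)4 (1 mol %, using the enantiomer that gives the 3S product), toluene, 4 Å MS, −20 to 0 °C, slow addition of 18 by syringe pump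
Reagents that add atoms: none
Why: Proposed new method: diazo ketone 18 loses N2 on the chiral Rh(II) carboxylate, and the catalyst-bound donor/acceptor carbene carbon (future C3) takes up a C–H bond of the ortho O–CH3 group through a six-membered transition state with C–C bond formation, so that the methyl carbon becomes C2; the closest known reaction types are the Rh(II)-catalysed 1,6-C–H insertion of 2-alkoxyphenyl diazo ketones to chroman-4-ones, the intramolecular C–H insertion of α-aryl-α-diazo ketones, and the enantioselective intermolecular insertion of aryl-substituted carbenoids into methyl ethers, whose combination on an aryl O–CH3 group is not established. The pyranone ring, the only ring formed, is closed as a six-membered ring by 1,6-insertion (C2–C3 bond). C3 is created directly as a C–H stereocentre at the carbene carbon, the face of the carbene that meets the C–H bond being fixed by the chiral ligand wall of the catalyst, so that no enol or enolate of the labile α-aryl ketone is formed. The step needs site selectivity against the normally faster 1,5-insertion on the ring-B side, which is secured because the 2'-oxygen carries a silyl group with no C–H on the atom next to oxygen, while 4'-OMe and 7-OTIPS cannot reach the carbene. Oxonium-ylide formation at the same methoxy oxygen should be reversible because methyl is a poor migrating group, the vinyl group cannot be reached within the molecule (meta relationship), and cyclopropanation or dimerisation between molecules is held back by slow addition at high dilution.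

**Step 10**
Reactants: 19 silyl-protected (3S)-isoflavanone
Product: 20 (3S)-3-[2,3-dihydroxy-4-methoxy-5-(2-methylbut-3-en-2-yl)phenyl]-7-hydroxychroman-4-one (CNP0134633.1)
Conditions: HF·pyridine (excess), THF, 0 °C, plastic vessel; pH 7 phosphate buffer work-up
Reagents that add atoms: none
Why: Fluoride-driven cleavage of the three aryl Si–O bonds under acidic, non-basic conditions should free the phenols without enolising C3 or opening the pyranone ring, and the alkene and the methyl ether are inert to it.

**Compound list**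

1 | 4-hydroxy-2-methoxybenzaldehyde | COc1cc(O)ccc1C=O | starting material
2 | triisopropylsilyl chloride | CC(C)[Si](Cl)(C(C)C)C(C)C | starting material
3 | 2-methoxy-4-(triisopropylsilyloxy)benzaldehyde | COc1cc(O[Si](C(C)C)(C(C)C)C(C)C)ccc1C=O | intermediate
4 | 2,3,4-trihydroxybenzaldehyde | O=Cc1ccc(O)c(O)c1O | starting material
5 | prenyl bromide | CC(C)=CCBr | starting material
6 | 2,3-dihydroxy-4-(3-methylbut-2-enyloxy)benzaldehyde | CC(C)=CCOc1ccc(C=O)c(O)c1O | intermediate
7 | 3,4-dihydroxy-5-(2-methylbut-3-en-2-yl)-6-oxocyclohexa-1,3-diene-1-carbaldehyde (ortho-dienone, racemic) | C=CC(C)(C)C1C=C(C=O)C(O)=C(O)C1=O | intermediate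
8 | 2,3,4-trihydroxy-5-(2-methylbut-3-en-2-yl)benzaldehyde | C=CC(C)(C)c1cc(C=O)c(O)c(O)c1O | intermediate
9 | iodomethane | CI | starting material
10 | 2,3-dihydroxy-4-methoxy-5-(2-methylbut-3-en-2-yl)benzaldehyde | C=CC(C)(C)c1cc(C=O)c(O)c(O)c1OC | intermediate
11 | tert-butyldimethylsilyl triflate | CC(C)(C)[Si](C)(C)OS(=O)(=O)C(F)(F)F | starting material
12 | 2,3-bis(tert-butyldimethylsilyloxy)-4-methoxy-5-(2-methylbut-3-en-2-yl)benzaldehyde | C=CC(C)(C)c1cc(C=O)c(O[Si](C)(C)C(C)(C)C)c(O[Si](C)(C)C(C)(C)C)c1OC | intermediate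
13 | p-toluenesulfonyl hydrazide | Cc1ccc(cc1)S(=O)(=O)NN | starting material
14 | (E)-tosylhydrazone of 12 | C=CC(C)(C)c1cc(/C=N/NS(=O)(=O)c2ccc(C)cc2)c(O[Si](C)(C)C(C)(C)C)c(O[Si](C)(C)C(C)(C)C)c1OC | intermediate
15 | [2,3-bis(tert-butyldimethylsilyloxy)-4-methoxy-5-(2-methylbut-3-en-2-yl)phenyl]diazomethane | C=CC(C)(C)c1cc(C=[N+]=[N-])c(O[Si](C)(C)C(C)(C)C)c(O[Si](C)(C)C(C)(C)C)c1OC | intermediate
16 | 1-[2-methoxy-4-(triisopropylsilyloxy)phenyl]-2-[2,3-bis(tert-butyldimethylsilyloxy)-4-methoxy-5-(2-methylbut-3-en-2-yl)phenyl]ethan-1-one | C=CC(C)(C)c1cc(CC(=O)c2ccc(O[Si](C(C)C)(C(C)C)C(C)C)cc2OC)c(O[Si](C)(C)C(C)(C)C)c(O[Si](C)(C)C(C)(C)C)c1OC | intermediate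
17 | 4-acetamidobenzenesulfonyl azide | CC(=O)Nc1ccc(cc1)S(=O)(=O)N=[N+]=[N-] | starting material
18 | 2-diazo derivative of 16 | C=CC(C)(C)c1cc(C(=[N+]=[N-])C(=O)c2ccc(O[Si](C(C)C)(C(C)C)C(C)C)cc2OC)c(O[Si](C)(C)C(C)(C)C)c(O[Si](C)(C)C(C)(C)C)c1OC | intermediate
19 | (3S)-3-[2,3-bis(tert-butyldimethylsilyloxy)-4-methoxy-5-(2-methylbut-3-en-2-yl)phenyl]-7-(triisopropylsilyloxy)chroman-4-one | C=CC(C)(C)c1cc([C@H]2COc3cc(O[Si](C(C)C)(C(C)C)C(C)C)ccc3C2=O)c(O[Si](C)(C)C(C)(C)C)c(O[Si](C)(C)C(C)(C)C)c1OC | intermediate
20 | (3S)-3-[2,3-dihydroxy-4-methoxy-5-(2-methylbut-3-en-2-yl)phenyl]-7-hydroxychroman-4-one | C=CC(C)(C)c1cc([C@H]2COc3cc(O)ccc3C2=O)c(O)c(O)c1OC | target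

**Step count and risks**

Total step count: 10. Longest linear sequence: 9 steps (steps 2 to 10, from compound 4).

Steps most likely to fail:

1. Step 9 (Proposed new method). The carbene may be diverted into oxonium-ylide rearrangement, dimerisation or cyclopropanation between molecules, or the insertion may proceed with poor facial selectivity. The fallback uses known chemistry and sets out from deoxybenzoin 16. Chelation-controlled cleavage of the methyl ether ortho to the ketone (MgI2·OEt2, toluene, 80 °C) should give 1-[2-hydroxy-4-(triisopropylsilyloxy)phenyl]-2-[2,3-bis(tert-butyldimethylsilyloxy)-4-methoxy-5-(2-methylbut-3-en-2-yl)phenyl]ethan-1-one F1. Condensation with DMF dimethyl acetal (toluene, 90 °C) should close it to the silyl-protected isoflavone F2. Ru(II)–TsDPEN transfer hydrogenation (HCO2H/Et3N) reduces the C2=C3 bond and then the ketone with dynamic kinetic resolution through the enolisable isoflavanone, and should give the cis-(3S,4S)-isoflavan-4-ol F3, the catalyst enantiomer being chosen for 3S. Dess–Martin oxidation (CH2Cl2, 0 °C) returns the ketone without touching C3 and comes back to the route at compound 19.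

2. Step 7. The diazo–aldehyde adduct may partition towards aryl migration or epoxide formation, the diazo compound may form azine or stilbene, and hot carbonate may cause partial desilylation. The fallback sets out from aldehyde 12 and replaces the homologation by an organozinc addition and oxidation. NaBH4 reduction (MeOH, 0 °C) should give [2,3-bis(tert-butyldimethylsilyloxy)-4-methoxy-5-(2-methylbut-3-en-2-yl)phenyl]methanol F4. MsCl/Et3N followed by LiCl (THF, 0 °C) should give the benzylic chloride F5. Zinc insertion (Zn dust, LiCl, THF, rt) should give the benzylzinc chloride F6, which is used in solution. Its MgCl2-promoted addition to aldehyde 3 should give the racemic secondary alcohol 1-[2-methoxy-4-(triisopropylsilyloxy)phenyl]-2-[2,3-bis(tert-butyldimethylsilyloxy)-4-methoxy-5-(2-methylbut-3-en-2-yl)phenyl]ethanol F7. Dess–Martin oxidation comes back to the route at compound 16.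

3. Step 3. The free catechol may degrade on prolonged heating, the new ortho-(1,1-dimethylallyl)phenol may cyclise to a dihydrobenzofuran, or an abnormal Claisen rearrangement may scramble the side chain. The fallback sets out from compound 4 and brings in the quaternary group by C–C coupling in place of the sigmatropic shift. Selective 4-O-methylation (MeI, NaHCO3, DMF) should give 2,3-dihydroxy-4-methoxybenzaldehyde F8. Bromination with NBS (MeCN, 0 °C) at C5 (para to the 2-OH, ortho to OMe, meta to CHO) should give 5-bromo-2,3-dihydroxy-4-methoxybenzaldehyde F9. Silylation (TBSOTf, 2,6-lutidine) should give 5-bromo-2,3-bis(tert-butyldimethylsilyloxy)-4-methoxybenzaldehyde F10. A ligand-controlled, γ-selective Pd-catalysed Suzuki–Miyaura coupling with prenylboronic acid pinacol ester (K3PO4, THF/H2O, 40 °C) should then deliver the 1,1-dimethylallyl group and comes back to the route at compound 12, which bypasses steps 2 to 5.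

**Further compounds**

F1 | step 9 | 1-[2-hydroxy-4-(triisopropylsilyloxy)phenyl]-2-[2,3-bis(tert-butyldimethylsilyloxy)-4-methoxy-5-(2-methylbut-3-en-2-yl)phenyl]ethan-1-one | C=CC(C)(C)c1cc(CC(=O)c2ccc(O[Si](C(C)C)(C(C)C)C(C)C)cc2O)c(O[Si](C)(C)C(C)(C)C)c(O[Si](C)(C)C(C)(C)C)c1OC
F2 | step 9 | 3-[2,3-bis(tert-butyldimethylsilyloxy)-4-methoxy-5-(2-methylbut-3-en-2-yl)phenyl]-7-(triisopropylsilyloxy)chromen-4-one | C=CC(C)(C)c1cc(C2=COc3cc(O[Si](C(C)C)(C(C)C)C(C)C)ccc3C2=O)c(O[Si](C)(C)C(C)(C)C)c(O[Si](C)(C)C(C)(C)C)c1OC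
F3 | step 9 | (3S,4S)-3-[2,3-bis(tert-butyldimethylsilyloxy)-4-methoxy-5-(2-methylbut-3-en-2-yl)phenyl]-7-(triisopropylsilyloxy)chroman-4-ol | C=CC(C)(C)c1cc([C@H]2COc3cc(O[Si](C(C)C)(C(C)C)C(C)C)ccc3[C@H]2O)c(O[Si](C)(C)C(C)(C)C)c(O[Si](C)(C)C(C)(C)C)c1OC
F4 | step 7 | [2,3-bis(tert-butyldimethylsilyloxy)-4-methoxy-5-(2-methylbut-3-en-2-yl)phenyl]methanol | C=CC(C)(C)c1cc(CO)c(O[Si](C)(C)C(C)(C)C)c(O[Si](C)(C)C(C)(C)C)c1OC
F5 | step 7 | 1-(chloromethyl)-2,3-bis(tert-butyldimethylsilyloxy)-4-methoxy-5-(2-methylbut-3-en-2-yl)benzene | C=CC(C)(C)c1cc(CCl)c(O[Si](C)(C)C(C)(C)C)c(O[Si](C)(C)C(C)(C)C)c1OC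
F6 | step 7 | [2,3-bis(tert-butyldimethylsilyloxy)-4-methoxy-5-(2-methylbut-3-en-2-yl)benzyl]zinc chloride | C=CC(C)(C)c1cc(C[Zn]Cl)c(O[Si](C)(C)C(C)(C)C)c(O[Si](C)(C)C(C)(C)C)c1OC
F7 | step 7 | 1-[2-methoxy-4-(triisopropylsilyloxy)phenyl]-2-[2,3-bis(tert-butyldimethylsilyloxy)-4-methoxy-5-(2-methylbut-3-en-2-yl)phenyl]ethanol (racemic) | C=CC(C)(C)c1cc(CC(O)c2ccc(O[Si](C(C)C)(C(C)C)C(C)C)cc2OC)c(O[Si](C)(C)C(C)(C)C)c(O[Si](C)(C)C(C)(C)C)c1OC
F8 | step 3 | 2,3-dihydroxy-4-methoxybenzaldehyde | COc1ccc(C=O)c(O)c1O
F9 | step 3 | 5-bromo-2,3-dihydroxy-4-methoxybenzaldehyde | COc1c(Br)cc(C=O)c(O)c1O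
F10 | step 3 | 5-bromo-2,3-bis(tert-butyldimethylsilyloxy)-4-methoxybenzaldehyde | COc1c(Br)cc(C=O)c(O[Si](C)(C)C(C)(C)C)c1O[Si](C)(C)C(C)(C)C
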